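**Plan**

1. The core is numbered as tetracyclo[6.4.0.0^2,7.0^3,6]dodecane: ring A (cyclohexane) = C1, C8–C12; ring B = C1, C2, C7, C8; ring C = C2, C3, C6, C7; ring D = C3–C6; the chain sits on C10.
2. Enabling feature: rings B, C and D hold C1–C8 as one unbranched eight-carbon chain, a folded octa-1,3,5,7-tetraene whose 8π, 6π and 4π closure bonds are the fusion bonds C1–C8 (A/B), C2–C7 (B/C) and C3–C6 (C/D).
3. Retrosynthetic cuts, in order: acetonide; C10–H and the C10–chain bond (alkenyl triflate plus alkylborane); ring-A oxygen back to the meso alkene C10=C11; C3–C6; C10=C11 (metathesis of two allyl groups); C2–C7 and C1–C8; the tetraene back to a dienediyne, cut at the diyne C–C bond into two C7 enynes.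
4. Forward: enynes → dienediyne → semi-hydrogenation, 8π, 6π (ring B and a cyclohexadiene) → metathesis (ring A) → 4π photoclosure (rings C and D) → diimide → epoxide, chiral-base rearrangement, enone, triflate → chain → hydrogenation → diol.
5. Stereochemistry: C1/C8 cis from conrotation of one E and one Z terminus, C2/C7 cis from disrotation, ring A anti to ring C from the thermodynamically exo allyl groups, ring D anti to ring B from the photoclosure; absolute configuration from desymmetrising a meso epoxide with a chiral lithium amide; C10 (S) from hydrogenation on the face of H1 and H8.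

Key step: step 6

Remark 1: reagents are taken to reach ring A from its convex face, the one carrying H1 and H8 (anti to ring B). On that basis carbon delivered to C10 through boron with retention would end trans to ring B, so the chain is placed on sp2 C10 and hydrogen is delivered last.

Remark 2: the sense of induction of the lithium amide is taken from cyclohexene oxide, where the (S)-diamine gives (S)-cyclohex-2-en-1-ol. Should the induction or the epoxide face prove opposite, the (R)-diamine is used.

**Route**

Step 1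
Reactants: 1 pent-1-en-4-yne
Product: 3 (E)-1-iodopenta-1,4-diene, via (E)-penta-1,4-dien-1-ylzirconocene chloride 2 (not isolated)
Conditions: Cp2Zr(H)Cl (1.05 equiv), CH2Cl2, 0 °C to rt, dark; then I2, 0 °C
Reagents that add atoms: iodine, [I][I]
Why: Hydrozirconation–iodination: Zr–H adds syn across the terminal alkyne (faster than across the monosubstituted alkene) with zirconium on the terminal carbon, and iodinolysis of the C–Zr bond with retention should give the E iodide.

Step 2
Reactants: 3 (E)-1-iodopenta-1,4-diene; 4 ethynyltrimethylsilane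
Product: 5 (E)-trimethyl(hepta-3,6-dien-1-yn-1-yl)silane
Conditions: Pd(PPh3)2Cl2 (2 mol%), CuI (4 mol%), Et3N, THF, rt
Reagents that add atoms: none
Why: Sonogashira coupling of an alkenyl iodide with a terminal alkyne keeps the E geometry and runs at room temperature, where the skipped diene should not isomerise.

Step 3
Reactants: 6 but-3-en-1-yltriphenylphosphonium bromide; 7 3-(trimethylsilyl)prop-2-ynal
Product: 9 (Z)-trimethyl(hepta-3,6-dien-1-yn-1-yl)silane, via (but-3-en-1-ylidene)triphenylphosphorane 8 (not isolated)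
Conditions: NaN(SiMe3)2, THF, −78 to 0 °C; then 7, −78 °C to rt
Reagents that add atoms: none
Why: Wittig olefination with a non-stabilised ylide under lithium-free conditions goes through the cis-oxaphosphetane, so the new C3=C4 bond should be Z.

Step 4
Reactants: 9 (Z)-trimethyl(hepta-3,6-dien-1-yn-1-yl)silane
Product: 10 (Z)-1-bromohepta-3,6-dien-1-yne
Conditions: N-bromosuccinimide, AgNO3 (10 mol%), acetone, rt, dark
Reagents that add atoms: N-bromosuccinimide, BrN1C(=O)CCC1=O
Why: Silver-catalysed bromodesilylation of a trimethylsilylalkyne (through the silver acetylide) gives the 1-bromoalkyne directly and leaves both alkenes alone.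

Step 5
Reactants: 5 (E)-trimethyl(hepta-3,6-dien-1-yn-1-yl)silane; 10 (Z)-1-bromohepta-3,6-dien-1-yne
Product: 12 (4E,10Z)-tetradeca-1,4,10,13-tetraene-6,8-diyne, via (E)-hepta-3,6-dien-1-yne 11 (not isolated)
Conditions: K2CO3, MeOH, rt; then CuCl (10 mol%), NH2OH·HCl, n-BuNH2, H2O, 10 added at 0 °C
Reagents that add atoms: none
Why: Methanolysis frees the volatile terminal alkyne in solution, and Cadiot–Chodkiewicz coupling of its copper acetylide with the bromoalkyne should give the unsymmetrical 1,3-diyne without touching either alkene geometry.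

Step 6
Reactants: 12 (4E,10Z)-tetradeca-1,4,10,13-tetraene-6,8-diyne
Product: 15 meso cis-7,8-diallylbicyclo[4.2.0]octa-2,4-diene (allyl groups exo), via (4E,6Z,8Z,10Z)-tetradeca-1,4,6,8,10,13-hexaene 13 (not isolated), via cis-7,8-diallylcycloocta-1,3,5-triene 14 (not isolated)
Conditions: H2 (1 atm; uptake stopped at 2 equiv), Pd/CaCO3 poisoned with Pb(OAc)2 (Lindlar catalyst), quinoline, CH2Cl2, 25 °C; filtered; then 40 °C
Reagents that add atoms: none
Why: Syn delivery of H2 to both alkynes on the poisoned palladium surface gives the (E,Z,Z,Z)-tetraene 13, which closes thermally by conrotatory 8π electrocyclisation to 14 and then by disrotatory 6π electrocyclisation to 15; the closest known reaction type is the semi-hydrogenation-triggered 8π–6π cascade of conjugated dienediynes to bicyclo[4.2.0]octa-2,4-dienes. The eight-membered ring of 14 closes in the conrotatory mode through the bond between the tetraene termini (C4–C11 of 13, later C1–C8 of the ladder), and ring B together with the cyclohexadiene closes in the disrotatory mode through C5–C10 of 13 (later C2–C7). The two allyl-bearing centres should come out cis because conrotation turns one E and one Z terminus (alkene geometry controls), and the two bridgehead centres cis to each other because the 6π closure is disrotatory (orbital symmetry controls). Their placement trans to the allyl groups (exo) is under thermodynamic control, the 6π closure being reversible at 40 °C and the endo isomer pressing both allyl groups onto the diene. The step needs alkyne-over-alkene chemoselectivity, secured by the conjugated diyne of the substrate binding the lead- and quinoline-poisoned surface far more strongly than its isolated vinyl groups and by stopping at two equivalents of H2, and it needs no regio- or enantiocontrol because both ends carry the same allyl group and 15 is meso.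

Step 7
Reactants: 15 meso cis-7,8-diallylbicyclo[4.2.0]octa-2,4-diene
Product: 16 meso cis-anti-cis-tricyclo[6.4.0.0^2,7]dodeca-3,5,10-triene (1,4,4a,4b,8a,8b-hexahydrobiphenylene)
Conditions: second-generation Grubbs catalyst (H2IMes)(PCy3)Cl2Ru=CHPh (3 mol%), CH2Cl2 (5 mM), 40 °C
Reagents that add atoms: none
Why: Ring-closing metathesis of the two cis, exo allyl groups closes the unstrained cyclohexene ring A on the face of ring B away from the diene, and the conjugated endocyclic diene is a poor metathesis partner.

Step 8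
Reactants: 16 meso cis-anti-cis-tricyclo[6.4.0.0^2,7]dodeca-3,5,10-triene
Product: 17 meso tetracyclo[6.4.0.0^2,7.0^3,6]dodeca-4,10-diene (all fusions cis; A anti to C, D anti to B)
Conditions: hν (254 nm, quartz), degassed pentane, 0 °C
Reagents that add atoms: none
Why: Photochemical disrotatory 4π electrocyclisation of a ring-fused cyclohexa-1,3-diene to a bicyclo[2.2.0]hex-2-ene forms C3–C6 (the conrotatory ring opening is blocked because it would place a trans double bond in an eight-membered ring), and the new cyclobutene should fold away from the endo hydrogens H1 and H8 of ring B, giving the anti ladder.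

Step 9
Reactants: 17 meso tetracyclo[6.4.0.0^2,7.0^3,6]dodeca-4,10-diene
Product: 18 meso tetracyclo[6.4.0.0^2,7.0^3,6]dodec-10-ene
Conditions: KO2CN=NCO2K, AcOH, MeOH, 0 °C to rt
Reagents that add atoms: none
Why: Diimide reduction is strongly accelerated by ring strain, so the bicyclo[2.2.0]hexene double bond should be saturated well before the unstrained cyclohexene, and no metal is present that could open a cyclobutane.

Step 10
Reactants: 18 meso tetracyclo[6.4.0.0^2,7.0^3,6]dodec-10-ene
Product: 19 meso 10,11-epoxytetracyclo[6.4.0.0^2,7.0^3,6]dodecane (oxirane oxygen cis to H1 and H8, trans to ring B)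
Conditions: mCPBA, NaHCO3, CH2Cl2, 0 °C
Reagents that add atoms: 3-chloroperoxybenzoic acid, OOC(=O)c1cccc(Cl)c1
Why: Prilezhaev epoxidation is concerted and syn, and attack on the convex face of the cis-fused bicyclo[4.2.0]octene should set C10 and C11 together as one meso epoxide; a minor syn epoxide, if formed, is a separable diastereomer.

Step 11
Reactants: 19 meso 10,11-epoxytetracyclo[6.4.0.0^2,7.0^3,6]dodecane
Product: 20 (10S)-tetracyclo[6.4.0.0^2,7.0^3,6]dodec-11-en-10-ol (OH trans to ring B; enantiomer as in the SMILES)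
Conditions: (S)-2-(pyrrolidin-1-ylmethyl)pyrrolidine, n-BuLi (1.5 equiv), THF, 0 °C; then 19, 0 °C to rt
Reagents that add atoms: none
Why: Enantioselective rearrangement of a meso epoxide to an allylic alcohol by syn β-elimination: the chiral lithium amide should remove one of the two enantiotopic protons cis to the oxirane (H12 and not H9), which fixes the absolute configuration of the whole molecule, while C10 keeps the epoxide configuration.

Step 12
Reactants: 20 (10S)-tetracyclo[6.4.0.0^2,7.0^3,6]dodec-11-en-10-ol
Product: 21 tetracyclo[6.4.0.0^2,7.0^3,6]dodec-11-en-10-one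
Conditions: Dess–Martin periodinane, NaHCO3, CH2Cl2, 0 °C to rt
Reagents that add atoms: none
Why: Dess–Martin oxidation of a secondary allylic alcohol under buffered, non-epimerising conditions turns C10 into the carbonyl carbon that will carry the chain.

Step 13
Reactants: 21 tetracyclo[6.4.0.0^2,7.0^3,6]dodec-11-en-10-one
Product: 23 tetracyclo[6.4.0.0^2,7.0^3,6]dodec-10-en-10-yl trifluoromethanesulfonate, via lithium tetracyclo[6.4.0.0^2,7.0^3,6]dodec-10-en-10-olate 22 (not isolated)
Conditions: LiBH(s-Bu)3, THF, −78 °C; then PhNTf2, −78 to 0 °C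
Reagents that add atoms: N-phenylbis(trifluoromethanesulfonimide), O=S(=O)(N(c1ccccc1)S(=O)(=O)C(F)(F)F)C(F)(F)F
Why: Conjugate hydride reduction of a β-unsubstituted cyclohexenone gives the enolate with its double bond fixed between C10 and C11, and O-triflation traps it, so the alkenyl triflate should form as a single regioisomer.

Step 14
Reactants: 24 2,2-dimethyl-1,3-dioxan-5-ol; 25 8-bromooct-1-ene
Product: 27 2,2-dimethyl-5-(oct-7-en-1-yloxy)-1,3-dioxane, via sodium 2,2-dimethyl-1,3-dioxan-5-olate 26 (not isolated)
Conditions: NaH, DMF, 0 °C; then 25, n-Bu4NI (cat.), rt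
Reagents that add atoms: none
Why: Williamson ether synthesis: the secondary alkoxide displaces bromide from the unhindered primary carbon, and the acetonide is stable to base.

Step 15
Reactants: 23 tetracyclo[6.4.0.0^2,7.0^3,6]dodec-10-en-10-yl trifluoromethanesulfonate; 27 2,2-dimethyl-5-(oct-7-en-1-yloxy)-1,3-dioxane
Product: 29 2,2-dimethyl-5-{[8-(tetracyclo[6.4.0.0^2,7.0^3,6]dodec-10-en-10-yl)octyl]oxy}-1,3-dioxane, via 9-[8-(2,2-dimethyl-1,3-dioxan-5-yloxy)octyl]-9-borabicyclo[3.3.1]nonane 28 (not isolated)
Conditions: 27, 9-BBN, THF, rt; then 23, Pd(dppf)Cl2 (5 mol%), K3PO4 (aq), DMF, 50 °C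
Reagents that add atoms: none
Why: B-alkyl Suzuki–Miyaura coupling: anti-Markovnikov hydroboration of the terminal alkene gives the primary alkylborane, which should couple with the alkenyl triflate without moving the ring double bond.

Step 16
Reactants: 29 2,2-dimethyl-5-{[8-(tetracyclo[6.4.0.0^2,7.0^3,6]dodec-10-en-10-yl)octyl]oxy}-1,3-dioxane
Product: 30 2,2-dimethyl-5-({8-[(10S)-tetracyclo[6.4.0.0^2,7.0^3,6]dodecan-10-yl]octyl}oxy)-1,3-dioxane (chain cis to ring B)
Conditions: H2 (1 atm), [Ir(cod)(PCy3)(py)]PF6 (5 mol%), CH2Cl2, rt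
Reagents that add atoms: none
Why: Homogeneous hydrogenation of the trisubstituted alkene with syn delivery of H2 to the convex face of the cis-fused bicyclo[4.2.0]octene (the face of H1 and H8, anti to ring B) should leave H10 cis to H1/H8 and the chain cis to ring B, that is (10S), and the iridium catalyst does not open cyclobutanes under these conditions.

Step 17
Reactants: 30 2,2-dimethyl-5-({8-[(10S)-tetracyclo[6.4.0.0^2,7.0^3,6]dodecan-10-yl]octyl}oxy)-1,3-dioxane
Product: 31 2-({8-[(1R,2S,3S,6R,7R,8S,10S)-tetracyclo[6.4.0.0^2,7.0^3,6]dodecan-10-yl]octyl}oxy)propane-1,3-diol (CNP0193334.1)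
Conditions: AcOH/H2O/THF (3:1:1), 40 °C
Reagents that add atoms: none
Why: Acid-catalysed hydrolysis of the 1,3-dioxane acetonide frees the two primary hydroxyls and leaves the ether, the saturated ladder and C10 untouched.

**Compound list**

1 | pent-1-en-4-yne | C=CCC#C | starting material
2 | (E)-penta-1,4-dien-1-ylzirconocene chloride | C=CC/C=C/[Zr](Cl)(C1C=CC=C1)C1C=CC=C1 | intermediate
3 | (E)-1-iodopenta-1,4-diene | C=CC/C=C/I | intermediate
4 | ethynyltrimethylsilane | C#C[Si](C)(C)C | starting material
5 | (E)-trimethyl(hepta-3,6-dien-1-yn-1-yl)silane | C=CC/C=C/C#C[Si](C)(C)C | intermediate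
6 | but-3-en-1-yltriphenylphosphonium bromide | C=CCC[P+](c1ccccc1)(c1ccccc1)c1ccccc1.[Br-] | starting material
7 | 3-(trimethylsilyl)prop-2-ynal | C[Si](C)(C)C#CC=O | starting material
8 | (but-3-en-1-ylidene)triphenylphosphorane | C=CCC=P(c1ccccc1)(c1ccccc1)c1ccccc1 | intermediate
9 | (Z)-trimethyl(hepta-3,6-dien-1-yn-1-yl)silane | C=CC/C=C\C#C[Si](C)(C)C | intermediate
10 | (Z)-1-bromohepta-3,6-dien-1-yne | C=CC/C=C\C#CBr | intermediate
11 | (E)-hepta-3,6-dien-1-yne | C=CC/C=C/C#C | intermediate
12 | (4E,10Z)-tetradeca-1,4,10,13-tetraene-6,8-diyne | C=CC/C=C/C#CC#C/C=C\CC=C | intermediate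
13 | (4E,6Z,8Z,10Z)-tetradeca-1,4,6,8,10,13-hexaene | C=CC/C=C/C=C\C=C/C=C\CC=C | intermediate
14 | meso cis-7,8-diallylcycloocta-1,3,5-triene | C=CC[C@@H]1C=CC=CC=C[C@@H]1CC=C | intermediate
15 | meso cis-7,8-diallylbicyclo[4.2.0]octa-2,4-diene, cis ring fusion, allyl groups exo | C=CC[C@@H]2[C@H](CC=C)[C@H]1C=CC=C[C@@H]21 | intermediate
16 | meso cis-anti-cis-tricyclo[6.4.0.0^2,7]dodeca-3,5,10-triene (1,4,4a,4b,8a,8b-hexahydrobiphenylene) | C1=CC[C@@H]2[C@H](C1)[C@H]1C=CC=C[C@@H]21 | intermediate
17 | meso tetracyclo[6.4.0.0^2,7.0^3,6]dodeca-4,10-diene, all fusions cis, A anti to C, D anti to B | C1=CC[C@@H]2[C@H](C1)[C@H]1[C@@H]3C=C[C@@H]3[C@@H]21 | intermediate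
18 | meso tetracyclo[6.4.0.0^2,7.0^3,6]dodec-10-ene, same relative configuration | C1=CC[C@@H]2[C@H](C1)[C@H]1[C@@H]3CC[C@@H]3[C@@H]21 | intermediate
19 | meso 10,11-epoxytetracyclo[6.4.0.0^2,7.0^3,6]dodecane, oxirane trans to ring B | O1[C@@H]2[C@H]1C[C@@H]3[C@H](C2)[C@H]2[C@@H]4CC[C@@H]4[C@@H]32 | intermediate
20 | (10S)-tetracyclo[6.4.0.0^2,7.0^3,6]dodec-11-en-10-ol, OH trans to ring B | O[C@@H]1C=C[C@@H]2[C@H](C1)[C@H]1[C@@H]3CC[C@@H]3[C@@H]21 | intermediate
21 | tetracyclo[6.4.0.0^2,7.0^3,6]dodec-11-en-10-one, enantiomer as in the SMILES | O=C1C=C[C@@H]2[C@H](C1)[C@H]1[C@@H]3CC[C@@H]3[C@@H]21 | intermediate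
22 | lithium tetracyclo[6.4.0.0^2,7.0^3,6]dodec-10-en-10-olate | [Li]OC1=CC[C@@H]2[C@H](C1)[C@H]1[C@@H]3CC[C@@H]3[C@@H]21 | intermediate
23 | tetracyclo[6.4.0.0^2,7.0^3,6]dodec-10-en-10-yl trifluoromethanesulfonate | O=S(=O)(OC1=CC[C@@H]2[C@H](C1)[C@H]1[C@@H]3CC[C@@H]3[C@@H]21)C(F)(F)F | intermediate
24 | 2,2-dimethyl-1,3-dioxan-5-ol | CC1(C)OCC(O)CO1 | starting material
25 | 8-bromooct-1-ene | C=CCCCCCCBr | starting material
26 | sodium 2,2-dimethyl-1,3-dioxan-5-olate | CC1(C)OCC([O-])CO1.[Na+] | intermediate
27 | 2,2-dimethyl-5-(oct-7-en-1-yloxy)-1,3-dioxane | CC1(C)OCC(CO1)OCCCCCCC=C | intermediate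
28 | 9-[8-(2,2-dimethyl-1,3-dioxan-5-yloxy)octyl]-9-borabicyclo[3.3.1]nonane | CC1(C)OCC(CO1)OCCCCCCCCB1C2CCCC1CCC2 | intermediate
29 | 2,2-dimethyl-5-{[8-(tetracyclo[6.4.0.0^2,7.0^3,6]dodec-10-en-10-yl)octyl]oxy}-1,3-dioxane | CC1(C)OCC(CO1)OCCCCCCCCC1=CC[C@@H]2[C@H](C1)[C@H]1[C@@H]3CC[C@@H]3[C@@H]21 | intermediate
30 | 2,2-dimethyl-5-({8-[(10S)-tetracyclo[6.4.0.0^2,7.0^3,6]dodecan-10-yl]octyl}oxy)-1,3-dioxane, chain cis to ring B | CC1(C)OCC(CO1)OCCCCCCCC[C@H]1CC[C@@H]2[C@H](C1)[C@H]1[C@@H]3CC[C@@H]3[C@@H]21 | intermediate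
31 | 2-({8-[(1R,2S,3S,6R,7R,8S,10S)-tetracyclo[6.4.0.0^2,7.0^3,6]dodecan-10-yl]octyl}oxy)propane-1,3-diol | OCC(CO)OCCCCCCCC[C@H]1CC[C@@H]2[C@H](C1)[C@H]1[C@@H]3CC[C@@H]3[C@@H]21 | target

**Count and risks**

Total step count: 17. Longest linear sequence: 14 steps (steps 1, 2, 5 to 13, 15 to 17).

Step 6. What may go wrong: loss of chemoselectivity on the palladium surface, that is over-reduction or double-bond migration at the two vinyl termini, or stalling at ene-yne stages that cannot cyclise. A [1,7]-hydrogen shift of the tetraene could also compete with the 8π closure. Fallback: setting out from 12, the alkynes are reduced not by surface hydrogenation but by electron transfer from zinc (Zn dust activated with Cu(OAc)2 and AgNO3, MeOH/H2O, 25 to 40 °C). This is a stoichiometric cis-reduction that only alkynes conjugated to an alkene undergo and that cannot touch or migrate the vinyl groups. The same tetraene 13 closes through 14 and the route is rejoined at 15; no new compound arises (F0).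

Step 16. What may go wrong: poor facial selectivity, with hydrogen delivered to the face syn to ring B or to both faces, which would give the C10 epimer. Fallback: if the syn face is the one that reacts, carbon instead of hydrogen is brought in on it, with boron as the carrier.
- Setting out from 18, hydroboration with (−)-Ipc2BH (from (+)-α-pinene and BH3·SMe2, THF, −25 °C) should give the B-alkyldiisopinocampheylborane F1 with boron on C10 cis to ring B. Acetaldehyde releases α-pinene to give the diethyl boronate F2, and pinacol gives the pinacol boronate F3.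
- In parallel 24 is alkylated with commercial 8-bromooct-1-yne (NaH, DMF) to the alkyne ether F4, which hydrozirconation–iodination (Cp2Zr(H)Cl, then I2) turns into the (E)-alkenyl iodide F5.
- Iodine–lithium exchange (t-BuLi, −78 °C) gives the alkenyllithium F6, which adds to F3 to form the lithium boronate complex F7. I2 and NaOMe then bring about the Zweifel olefination (1,2-migration with retention at C10, then anti elimination) to give the (Z)-alkene F8.
- Hydrogenation of F8 (H2, [Ir(cod)(PCy3)(py)]PF6) creates no stereocentre and returns to the route at 30.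

Step 8. What may go wrong: photochemical loss of material before useful conversion, by cycloreversion across ring B to an arene and a diene, by ring opening, or by secondary photolysis, and incomplete anti selectivity. Fallback: the closure is moved one stage earlier, before ring A is fused onto ring B. The same competing photoprocesses remain possible for 15, so this is a partial remedy only.
- Setting out from 15, irradiation (254 nm, pentane, 0 °C) of the simple 7,8-dialkylbicyclo[4.2.0]octa-2,4-diene, run to partial conversion with recovery of 15, should give cis-7,8-diallyl-anti-tricyclo[4.2.0.0^2,5]oct-3-ene F9.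
- One equivalent of diimide (KO2CN=NCO2K, AcOH) saturates the strained cyclobutene ahead of the allyl groups to give cis-7,8-diallyl-anti-tricyclo[4.2.0.0^2,5]octane F10. This must precede metathesis, because the ruthenium carbene would open a strained cyclobutene.
- Ring-closing metathesis with the second-generation Grubbs catalyst then closes ring A and rejoins the route at 18.

**Further compounds**

F0 | step 6 | none | none
F1 | step 16 | B-[(10S)-tetracyclo[6.4.0.0^2,7.0^3,6]dodecan-10-yl]diisopinocampheylborane (boron cis to ring B) | B([C@H]1CC[C@@H]2[C@H](C1)[C@H]1[C@@H]3CC[C@@H]3[C@@H]21)([C@@H]1C[C@@H]2C[C@H]([C@H]1C)C2(C)C)[C@@H]1C[C@@H]2C[C@H]([C@H]1C)C2(C)C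
F2 | step 16 | diethyl tetracyclo[6.4.0.0^2,7.0^3,6]dodecan-10-ylboronate | CCOB(OCC)[C@H]1CC[C@@H]2[C@H](C1)[C@H]1[C@@H]3CC[C@@H]3[C@@H]21
F3 | step 16 | 4,4,5,5-tetramethyl-2-(tetracyclo[6.4.0.0^2,7.0^3,6]dodecan-10-yl)-1,3,2-dioxaborolane | CC1(C)OB(OC1(C)C)[C@H]1CC[C@@H]2[C@H](C1)[C@H]1[C@@H]3CC[C@@H]3[C@@H]21
F4 | step 16 | 2,2-dimethyl-5-(oct-7-yn-1-yloxy)-1,3-dioxane | CC1(C)OCC(CO1)OCCCCCCC#C
F5 | step 16 | (E)-5-[(8-iodooct-7-en-1-yl)oxy]-2,2-dimethyl-1,3-dioxane | CC1(C)OCC(CO1)OCCCCCC/C=C/I
F6 | step 16 | (E)-8-(2,2-dimethyl-1,3-dioxan-5-yloxy)oct-1-en-1-yllithium | CC1(C)OCC(CO1)OCCCCCC/C=C/[Li]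
F7 | step 16 | lithium alkenyl(alkyl)pinacolatoborate from F3 and F6 | [Li+].CC1(C)OCC(CO1)OCCCCCC/C=C/[B-]1(OC(C)(C)C(C)(C)O1)[C@H]1CC[C@@H]2[C@H](C1)[C@H]1[C@@H]3CC[C@@H]3[C@@H]21
F8 | step 16 | (Z)-2,2-dimethyl-5-{[8-(tetracyclo[6.4.0.0^2,7.0^3,6]dodecan-10-yl)oct-7-en-1-yl]oxy}-1,3-dioxane | CC1(C)OCC(CO1)OCCCCCC/C=C\[C@H]1CC[C@@H]2[C@H](C1)[C@H]1[C@@H]3CC[C@@H]3[C@@H]21
F9 | step 8 | meso cis-7,8-diallyl-anti-tricyclo[4.2.0.0^2,5]oct-3-ene | C=CC[C@@H]2[C@H](CC=C)[C@H]1[C@@H]3C=C[C@@H]3[C@@H]21
F10 | step 8 | meso cis-7,8-diallyl-anti-tricyclo[4.2.0.0^2,5]octane | C=CC[C@@H]2[C@H](CC=C)[C@H]1[C@@H]3CC[C@@H]3[C@@H]21
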